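**Plan**

1. Retrosynthesis (isoflavanone numbering; ring A is the benzo ring, ring C the pyranone O1–C4, ring B the pendant aryl C1'–C6'): the two aryl silyl ethers are cut last, then ring C is opened at C2–C3. This returns C2 to the methyl of a ring A ortho-methoxy group and C3 to a diazo carbon between the C4 ketone and ring B.
2. The diazo ketone goes back to a deoxybenzoin, cut at C3–C4 into a ring B benzaldehyde and a ring A α-aminophosphonate. On ring B, the C5'–CMe2 bond is cut back to an O2'-(1,1-dimethylallyl) ether and C1'–CHO back to 2,3-dimethoxyphenol.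
3. Forward: ortho-formylation and O-propargylation of 2,3-dimethoxyphenol; olefination/hydrolysis joins C3–C4; semihydrogenation and a para-Claisen shift carry the C5 unit from O2' to C5'; silylation and diazo transfer follow. Ring C is the only ring formed and closes in the penultimate step.
4. Enabling feature: C2 is a methylene held between O1 and C3, so it can enter as the OCH3 carbon on ring A ortho to the C4 carbonyl, in a 1,6-relationship to a carbene at C3.
5. Stereochemistry: the single stereocentre C3 is created in the C–H insertion under control of the chiral dirhodium carboxylate Rh2(S-PTTL)4 (PTTL = N-phthaloyl-tert-leucinate). It is then kept away from base by an acidic fluoride deprotection.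

Key step: step 10

Remark on the chemistry: the sense of induction of Rh2(S-PTTL)4 with this substrate is assumed to give (R) at C3; should it give (S), the enantiomeric catalyst Rh2(R-PTTL)4 is used in step 10 with nothing else changed.

**Route**

Step 1
Reactants: 1 2,3-dimethoxyphenol
Product: 3 2-hydroxy-3,4-dimethoxybenzaldehyde, via 6-(hydroxymethyl)-2,3-dimethoxyphenol 2 (not isolated)
Conditions: MgCl2, Et3N, (CH2O)n, MeCN, reflux
Reagents that add atoms: paraformaldehyde (as formaldehyde), C=O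
Why: Casnati–Skattebøl ortho-formylation, in which the magnesium phenoxide delivers formaldehyde to the only free ortho position (C6) and the salicyl alcohol 2 is oxidised in the flask by hydride transfer to a second formaldehyde.

Step 2
Reactants: 3 2-hydroxy-3,4-dimethoxybenzaldehyde; 4 3-chloro-3-methylbut-1-yne
Product: 5 3,4-dimethoxy-2-[(2-methylbut-3-yn-2-yl)oxy]benzaldehyde
Conditions: DBU, CuCl2·2H2O (cat.), MeCN, 0 °C → rt
Reagents that add atoms: none
Why: Copper-catalysed propargylic etherification of a phenoxide with a tertiary propargylic chloride (substitution via a copper acetylide/allenylidene), the standard entry to aryl 1,1-dimethylpropargyl ethers, which tolerates acidic electron-poor phenols and places the future C5 unit on O2'.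

Step 3
Reactants: 6 4-hydroxy-2-methoxybenzaldehyde
Product: 7 2-methoxy-4-[(triisopropylsilyl)oxy]benzaldehyde
Conditions: TIPSCl, imidazole, DMF, rt
Reagents that add atoms: triisopropylsilyl chloride, CC(C)[Si](Cl)(C(C)C)C(C)C
Why: Silyl ether formation on the unhindered phenol, the TIPS group being chosen because it should withstand the carbonate base and aqueous acid of step 5.

Step 4
Reactants: 7 2-methoxy-4-[(triisopropylsilyl)oxy]benzaldehyde
Product: 9 diphenyl [{2-methoxy-4-[(triisopropylsilyl)oxy]phenyl}(phenylamino)methyl]phosphonate (racemic), via N-phenyl aldimine 8 (not isolated)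
Conditions: PhNH2, i-PrOH, rt; then (PhO)2P(O)H, rt
Reagents that add atoms: aniline, Nc1ccccc1; diphenyl phosphite, O=[PH](Oc1ccccc1)Oc1ccccc1
Why: Kabachnik–Fields reaction, in which aniline condenses to aldimine 8 and diphenyl phosphite adds across the C=N bond to give the α-aminophosphonate as a racemate whose stereocentre disappears in step 5.

Step 5
Reactants: 9 diphenyl [{2-methoxy-4-[(triisopropylsilyl)oxy]phenyl}(phenylamino)methyl]phosphonate; 5 3,4-dimethoxy-2-[(2-methylbut-3-yn-2-yl)oxy]benzaldehyde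
Product: 11 2-{3,4-dimethoxy-2-[(2-methylbut-3-yn-2-yl)oxy]phenyl}-1-{2-methoxy-4-[(triisopropylsilyl)oxy]phenyl}ethan-1-one, via N-phenyl enamine 10 (not isolated)
Conditions: Cs2CO3, THF/i-PrOH (4:1), rt; then 3 M aq. HCl, rt
Reagents that add atoms: water, O
Why: Horner–Wadsworth–Emmons olefination of the α-aminophosphonate anion with the non-enolisable aldehyde 5 forms the C3–C4 bond as enamine 10, and acid hydrolysis of this masked ketone places the carbonyl on the ring A side, a standard route to aryl benzyl ketones.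

Step 6
Reactants: 11 2-{3,4-dimethoxy-2-[(2-methylbut-3-yn-2-yl)oxy]phenyl}-1-{2-methoxy-4-[(triisopropylsilyl)oxy]phenyl}ethan-1-one
Product: 12 2-{3,4-dimethoxy-2-[(2-methylbut-3-en-2-yl)oxy]phenyl}-1-{2-methoxy-4-[(triisopropylsilyl)oxy]phenyl}ethan-1-one
Conditions: H2 (1 atm), Pd/CaCO3 poisoned with Pb(OAc)2, quinoline, EtOAc, rt
Reagents that add atoms: none
Why: Lindlar semihydrogenation of the terminal alkyne stops at the alkene because the lead- and quinoline-poisoned palladium does not reduce alkenes, aryl ketones or silyl ethers.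

Step 7
Reactants: 12 2-{3,4-dimethoxy-2-[(2-methylbut-3-en-2-yl)oxy]phenyl}-1-{2-methoxy-4-[(triisopropylsilyl)oxy]phenyl}ethan-1-one
Product: 14 2-[2-hydroxy-3,4-dimethoxy-5-(2-methylbut-3-en-2-yl)phenyl]-1-{2-methoxy-4-[(triisopropylsilyl)oxy]phenyl}ethan-1-one, via ortho-prenyl cyclohexadienone 13 (not isolated)
Conditions: N,N-diethylaniline, 140 °C, argon
Reagents that add atoms: none
Why: para-Claisen rearrangement (Claisen then Cope): the [3,3] shift to a blocked ortho carbon gives dienone 13, which cannot enolise and passes the allyl unit on by a second [3,3] shift to the free para position C5', the double allylic inversion restoring the 1,1-dimethylallyl group before tautomerisation to the phenol.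

Step 8
Reactants: 14 2-[2-hydroxy-3,4-dimethoxy-5-(2-methylbut-3-en-2-yl)phenyl]-1-{2-methoxy-4-[(triisopropylsilyl)oxy]phenyl}ethan-1-one
Product: 15 2-[2-{[tert-butyl(dimethyl)silyl]oxy}-3,4-dimethoxy-5-(2-methylbut-3-en-2-yl)phenyl]-1-{2-methoxy-4-[(triisopropylsilyl)oxy]phenyl}ethan-1-one
Conditions: TBSCl, imidazole, DMAP (cat.), DMF, 40 °C
Reagents that add atoms: tert-butyldimethylsilyl chloride, CC(C)(C)[Si](C)(C)Cl
Why: Silyl ether formation on the hindered phenol under imidazole/DMAP catalysis, mild enough to leave the enolisable ketone untouched, giving a 2'-O group that has neither an O–C–H bond nor a carbonyl oxygen within reach of C3.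

Step 9
Reactants: 15 2-[2-{[tert-butyl(dimethyl)silyl]oxy}-3,4-dimethoxy-5-(2-methylbut-3-en-2-yl)phenyl]-1-{2-methoxy-4-[(triisopropylsilyl)oxy]phenyl}ethan-1-one
Product: 16 2-[2-{[tert-butyl(dimethyl)silyl]oxy}-3,4-dimethoxy-5-(2-methylbut-3-en-2-yl)phenyl]-2-diazo-1-{2-methoxy-4-[(triisopropylsilyl)oxy]phenyl}ethan-1-one
Conditions: p-ABSA, DBU, MeCN, 0 °C → rt
Reagents that add atoms: 4-acetamidobenzenesulfonyl azide, CC(=O)Nc1ccc(cc1)S(=O)(=O)N=[N+]=[N-]
Why: Regitz diazo transfer: DBU deprotonates the benzylic α-keto methylene and the enolate attacks the sulfonyl azide, which then leaves as the sulfonamide to give the α-aryl-α-diazo ketone.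

Step 10
Reactants: 16 2-[2-{[tert-butyl(dimethyl)silyl]oxy}-3,4-dimethoxy-5-(2-methylbut-3-en-2-yl)phenyl]-2-diazo-1-{2-methoxy-4-[(triisopropylsilyl)oxy]phenyl}ethan-1-one
Product: 17 (3R)-3-[2-{[tert-butyl(dimethyl)silyl]oxy}-3,4-dimethoxy-5-(2-methylbut-3-en-2-yl)phenyl]-7-[(triisopropylsilyl)oxy]chroman-4-one
Conditions: Rh2(S-PTTL)4 (1 mol%), CH2Cl2, −20 °C → rt, slow addition of 16 at high dilution
Reagents that add atoms: none
Why: Proposed new method: Rh2(S-PTTL)4 should expel N2 from 16 to give an electrophilic aryl/keto (donor/acceptor) rhodium carbene at C3, which takes up hydride from the ortho-OCH3 of ring A through a three-centre transition state while the C2–C3 bond forms; the closest known reaction types are the dirhodium-catalysed 1,6-C–H insertion of o-alkoxyaryl diazo ketones into ether α-C–H bonds that gives chroman-4-ones and the intermolecular insertion of donor/acceptor carbenes into methyl ethers. Ring C closes as a six-membered ring by this 1,6-insertion across O1–C8a–C4a–C4, the carbene carbon becoming C3 and the former methyl carbon C2. The new stereocentre C3 is set under catalyst control, the chiral phthalimido carboxylate ligands exposing one face of the carbene to the incoming C–H bond. The step needs insertion to outrun capture of the carbene by the methoxy oxygen (five-membered oxonium ylide), and because methyl is a poor migrating group that ylide should revert to the carbene. The substrate offers no better site, since O2' carries a silyl group with no O–C–H bond and no carbonyl oxygen, the 3'- and 4'-methoxy groups cannot reach C3, and the hindered vinyl group sits meta on ring B, so only intermolecular reactions compete and slow addition at high dilution suppresses them.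

Step 11
Reactants: 17 (3R)-3-[2-{[tert-butyl(dimethyl)silyl]oxy}-3,4-dimethoxy-5-(2-methylbut-3-en-2-yl)phenyl]-7-[(triisopropylsilyl)oxy]chroman-4-one
Product: 18 (R)-pervilleanone [(3R)-7-hydroxy-3-[2-hydroxy-3,4-dimethoxy-5-(2-methylbut-3-en-2-yl)phenyl]chroman-4-one]
Conditions: HF·pyridine, pyridine, THF, 0 °C → rt; neutral aqueous work-up
Reagents that add atoms: none
Why: Fluoride-induced cleavage of both aryl silyl ethers (desilylation) under weakly acidic, buffered conditions that should not enolise the C4 ketone, so the C3 stereocentre and the terminal alkene are kept.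

**Compound list**

1 | 2,3-dimethoxyphenol | COc1cccc(O)c1OC | starting material
2 | 6-(hydroxymethyl)-2,3-dimethoxyphenol | COc1ccc(CO)c(O)c1OC | intermediate
3 | 2-hydroxy-3,4-dimethoxybenzaldehyde | COc1ccc(C=O)c(O)c1OC | intermediate
4 | 3-chloro-3-methylbut-1-yne | C#CC(C)(C)Cl | starting material
5 | 3,4-dimethoxy-2-[(2-methylbut-3-yn-2-yl)oxy]benzaldehyde | COc1ccc(C=O)c(OC(C)(C)C#C)c1OC | intermediate
6 | 4-hydroxy-2-methoxybenzaldehyde | COc1cc(O)ccc1C=O | starting material
7 | 2-methoxy-4-[(triisopropylsilyl)oxy]benzaldehyde | COc1cc(O[Si](C(C)C)(C(C)C)C(C)C)ccc1C=O | intermediate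
8 | (E)-1-{2-methoxy-4-[(triisopropylsilyl)oxy]phenyl}-N-phenylmethanimine | COc1cc(O[Si](C(C)C)(C(C)C)C(C)C)ccc1/C=N/c1ccccc1 | intermediate
9 | diphenyl [{2-methoxy-4-[(triisopropylsilyl)oxy]phenyl}(phenylamino)methyl]phosphonate, racemic | COc1cc(O[Si](C(C)C)(C(C)C)C(C)C)ccc1C(Nc1ccccc1)P(=O)(Oc1ccccc1)Oc1ccccc1 | intermediate
10 | 2-{3,4-dimethoxy-2-[(2-methylbut-3-yn-2-yl)oxy]phenyl}-1-{2-methoxy-4-[(triisopropylsilyl)oxy]phenyl}-N-phenylethen-1-amine (E/Z mixture, in equilibrium with the ketimine) | COc1cc(O[Si](C(C)C)(C(C)C)C(C)C)ccc1C(Nc1ccccc1)=Cc1ccc(OC)c(OC)c1OC(C)(C)C#C | intermediate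
11 | 2-{3,4-dimethoxy-2-[(2-methylbut-3-yn-2-yl)oxy]phenyl}-1-{2-methoxy-4-[(triisopropylsilyl)oxy]phenyl}ethan-1-one | COc1cc(O[Si](C(C)C)(C(C)C)C(C)C)ccc1C(=O)Cc1ccc(OC)c(OC)c1OC(C)(C)C#C | intermediate
12 | 2-{3,4-dimethoxy-2-[(2-methylbut-3-en-2-yl)oxy]phenyl}-1-{2-methoxy-4-[(triisopropylsilyl)oxy]phenyl}ethan-1-one | COc1cc(O[Si](C(C)C)(C(C)C)C(C)C)ccc1C(=O)Cc1ccc(OC)c(OC)c1OC(C)(C)C=C | intermediate
13 | 2,3-dimethoxy-6-(3-methylbut-2-en-1-yl)-6-(2-{2-methoxy-4-[(triisopropylsilyl)oxy]phenyl}-2-oxoethyl)cyclohexa-2,4-dien-1-one, racemic | COc1cc(O[Si](C(C)C)(C(C)C)C(C)C)ccc1C(=O)CC1(CC=C(C)C)C=CC(OC)=C(OC)C1=O | intermediate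
14 | 2-[2-hydroxy-3,4-dimethoxy-5-(2-methylbut-3-en-2-yl)phenyl]-1-{2-methoxy-4-[(triisopropylsilyl)oxy]phenyl}ethan-1-one | COc1cc(O[Si](C(C)C)(C(C)C)C(C)C)ccc1C(=O)Cc1cc(C(C)(C)C=C)c(OC)c(OC)c1O | intermediate
15 | 2-[2-{[tert-butyl(dimethyl)silyl]oxy}-3,4-dimethoxy-5-(2-methylbut-3-en-2-yl)phenyl]-1-{2-methoxy-4-[(triisopropylsilyl)oxy]phenyl}ethan-1-one | COc1cc(O[Si](C(C)C)(C(C)C)C(C)C)ccc1C(=O)Cc1cc(C(C)(C)C=C)c(OC)c(OC)c1O[Si](C)(C)C(C)(C)C | intermediate
16 | 2-[2-{[tert-butyl(dimethyl)silyl]oxy}-3,4-dimethoxy-5-(2-methylbut-3-en-2-yl)phenyl]-2-diazo-1-{2-methoxy-4-[(triisopropylsilyl)oxy]phenyl}ethan-1-one | COc1cc(O[Si](C(C)C)(C(C)C)C(C)C)ccc1C(=O)C(=[N+]=[N-])c1cc(C(C)(C)C=C)c(OC)c(OC)c1O[Si](C)(C)C(C)(C)C | intermediate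
17 | (3R)-3-[2-{[tert-butyl(dimethyl)silyl]oxy}-3,4-dimethoxy-5-(2-methylbut-3-en-2-yl)phenyl]-7-[(triisopropylsilyl)oxy]chroman-4-one | C=CC(C)(C)c1cc([C@@H]2COc3cc(O[Si](C(C)C)(C(C)C)C(C)C)ccc3C2=O)c(O[Si](C)(C)C(C)(C)C)c(OC)c1OC | intermediate
18 | (R)-pervilleanone, (3R)-7-hydroxy-3-[2-hydroxy-3,4-dimethoxy-5-(2-methylbut-3-en-2-yl)phenyl]chroman-4-one | C=CC(C)(C)c1cc([C@@H]2COc3cc(O)ccc3C2=O)c(O)c(OC)c1OC | target

**Step count and risks**

Total steps: 11. Longest linear sequence: 9 steps (steps 1, 2, 5–11 from 1; equally steps 3–11 from 6).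

Steps most likely to fail:

1. Step 10 (the proposed new method). The carbene may be captured by the ortho-methoxy oxygen, giving an oxonium ylide that then transfers its methyl group instead of undergoing C–H insertion. Enantiofacial discrimination at the carbene carbon may also be insufficient. The fallback uses known chemistry, sets out from 15 and comes back to the route at 17. BCl3 (CH2Cl2, −78 °C) should cleave only the methyl ether chelated to the ketone and give 2-[2-{[tert-butyl(dimethyl)silyl]oxy}-3,4-dimethoxy-5-(2-methylbut-3-en-2-yl)phenyl]-1-{2-hydroxy-4-[(triisopropylsilyl)oxy]phenyl}ethan-1-one F1. Heating F1 with N,N-dimethylformamide dimethyl acetal (toluene, 90 °C) supplies C2 and closes ring C to the isoflavone F2. Noyori-type asymmetric transfer hydrogenation with RuCl[(R,R)-TsDPEN](p-cymene) and HCO2H/Et3N (EtOAc, 40 °C) should reduce the C2=C3 bond and then the ketone, with dynamic kinetic resolution of the rapidly enolising C3 centre, to the cis-(3R,4R)-isoflavan-4-ol F3. Dess–Martin periodinane (CH2Cl2, rt) should then reoxidise C4 without touching C3 and deliver 17.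

2. Step 7. The tertiary allyl ether may ionise and lose isoprene, or the freed phenol may undergo cyclodehydration onto the neighbouring ketone at the reaction temperature, before the Cope shift delivers the para product. The fallback replaces the sigmatropic transfer by a cross-coupling, sets out from 3 and comes back at 15. NBS (MeCN, 0 °C) should brominate the position para to the hydroxyl and give 5-bromo-2-hydroxy-3,4-dimethoxybenzaldehyde F4. A γ-selective Suzuki–Miyaura allylation with potassium trifluoro(3-methylbut-2-en-1-yl)borate (Pd(OAc)2, 1,1'-bis(di-tert-butylphosphino)ferrocene, K2CO3, THF/H2O, reflux) should give 2-hydroxy-3,4-dimethoxy-5-(2-methylbut-3-en-2-yl)benzaldehyde F5. TBSCl/imidazole (DMF) should give its silyl ether, 2-{[tert-butyl(dimethyl)silyl]oxy}-3,4-dimethoxy-5-(2-methylbut-3-en-2-yl)benzaldehyde F6. Horner–Wadsworth–Emmons olefination with 9 (NaH, THF, 0 °C → rt) should give the N-phenyl enamine F7, and dilute aqueous HCl should hydrolyse it to 15.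

3. Step 2. The phenoxide is hindered on both sides and deactivated by conjugation with the aldehyde, so O-alkylation may be slow and the propargylic chloride may be lost by elimination. The fallback makes the allyl ether directly by π-allyl chemistry, sets out from 3 and comes back at 12. Tsuji–Trost O-allylation with tert-butyl 2-methylbut-3-en-2-yl carbonate and Pd(PPh3)4 (THF, 0 °C, kinetic attack at the more substituted allyl terminus) should give 3,4-dimethoxy-2-[(2-methylbut-3-en-2-yl)oxy]benzaldehyde F8. Olefination with 9 (Cs2CO3, THF/i-PrOH, rt) should give the N-phenyl enamine F9, and hydrolysis with aqueous acetic acid should give 12, so that step 6 is no longer needed.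

**Further compounds**

F1 | step 10 | 2-[2-{[tert-butyl(dimethyl)silyl]oxy}-3,4-dimethoxy-5-(2-methylbut-3-en-2-yl)phenyl]-1-{2-hydroxy-4-[(triisopropylsilyl)oxy]phenyl}ethan-1-one | Oc1cc(O[Si](C(C)C)(C(C)C)C(C)C)ccc1C(=O)Cc1cc(C(C)(C)C=C)c(OC)c(OC)c1O[Si](C)(C)C(C)(C)C
F2 | step 10 | 3-[2-{[tert-butyl(dimethyl)silyl]oxy}-3,4-dimethoxy-5-(2-methylbut-3-en-2-yl)phenyl]-7-[(triisopropylsilyl)oxy]-4H-chromen-4-one | C=CC(C)(C)c1cc(-c2coc3cc(O[Si](C(C)C)(C(C)C)C(C)C)ccc3c2=O)c(O[Si](C)(C)C(C)(C)C)c(OC)c1OC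
F3 | step 10 | (3R,4R)-3-[2-{[tert-butyl(dimethyl)silyl]oxy}-3,4-dimethoxy-5-(2-methylbut-3-en-2-yl)phenyl]-7-[(triisopropylsilyl)oxy]chroman-4-ol (cis) | C=CC(C)(C)c1cc([C@@H]2COc3cc(O[Si](C(C)C)(C(C)C)C(C)C)ccc3[C@@H]2O)c(O[Si](C)(C)C(C)(C)C)c(OC)c1OC
F4 | step 7 | 5-bromo-2-hydroxy-3,4-dimethoxybenzaldehyde | COc1c(Br)cc(C=O)c(O)c1OC
F5 | step 7 | 2-hydroxy-3,4-dimethoxy-5-(2-methylbut-3-en-2-yl)benzaldehyde | COc1c(C(C)(C)C=C)cc(C=O)c(O)c1OC
F6 | step 7 | 2-{[tert-butyl(dimethyl)silyl]oxy}-3,4-dimethoxy-5-(2-methylbut-3-en-2-yl)benzaldehyde | COc1c(C(C)(C)C=C)cc(C=O)c(O[Si](C)(C)C(C)(C)C)c1OC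
F7 | step 7 | 2-[2-{[tert-butyl(dimethyl)silyl]oxy}-3,4-dimethoxy-5-(2-methylbut-3-en-2-yl)phenyl]-1-{2-methoxy-4-[(triisopropylsilyl)oxy]phenyl}-N-phenylethen-1-amine | COc1cc(O[Si](C(C)C)(C(C)C)C(C)C)ccc1C(Nc1ccccc1)=Cc1cc(C(C)(C)C=C)c(OC)c(OC)c1O[Si](C)(C)C(C)(C)C
F8 | step 2 | 3,4-dimethoxy-2-[(2-methylbut-3-en-2-yl)oxy]benzaldehyde | COc1ccc(C=O)c(OC(C)(C)C=C)c1OC
F9 | step 2 | 2-{3,4-dimethoxy-2-[(2-methylbut-3-en-2-yl)oxy]phenyl}-1-{2-methoxy-4-[(triisopropylsilyl)oxy]phenyl}-N-phenylethen-1-amine | COc1cc(O[Si](C(C)C)(C(C)C)C(C)C)ccc1C(Nc1ccccc1)=Cc1ccc(OC)c(OC)c1OC(C)(C)C=C
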